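## Structural features

The target is a 2,3-dihydrobenzofuran: the heterocycle (O1, C2, C3) is fused to benzene ring A through C3a and C7a. Ring A carries a methoxy group at C7 and an acetyl group at C5; C2 carries a 4-hydroxy-3,5-dimethoxyphenyl (syringyl) ring and C3 a hydroxymethyl group. The only stereocentres are the neighbours C2 and C3, (2S,3R), with aryl and hydroxymethyl trans. The C2–O1 bond is a p-hydroxybenzyl aryl ether whose leaving group is a para-acyl phenoxide, so the free phenol can open the ring to a quinone methide under hot base or acid. C3–H is benzylic, the ring can be dehydrogenated to a benzofuran, the methyl ketone is enolisable, and both arenes are sensitive to oxidants and electrophilic halogen. The real difficulty is to join two different oxygenated arenes through a two-carbon unit with absolute control at two adjacent carbons and the correct 1,2,3,5-pattern on ring A. The key step exploits the place of O1 on C7a between the C7 methoxy group and C3a: an aryl iodide with iodine at C7a has one ortho position blocked and a single ortho C–H at C3a, so ortho C–H alkylation followed by ipso C–O closure can form C3–C3a and O1–C7a in one operation. A cis-epoxide across C2–C3 supplies both stereocentres and becomes the trans ring, because C3 is inverted and C2 is retained.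

## Logic of the disconnections

10 to 9: the acyl–oxygen bond at the syringyl oxygen is cut. The phenol is set free last because, once free, it labilises C2–O1; until then the acyloxy group keeps the C2 aryl ring electron-poor. The forward step must be a deacylation mild enough not to open the heterocycle of 10. A sulfonate in this position would need hot hydroxide and is avoided for that reason.

9 to 8: the benzyl–oxygen bond of the primary ether is cut. During the annulation the C3 hydroxymethyl oxygen must carry a group that cannot move to a neighbouring alkoxide. A silyl ether could shift to the C2 alkoxide through a six-membered silicate and let the primary alkoxide close an isomeric five-membered ring onto C7a. A benzylic ether cannot. The forward step must remove it oxidatively while the phenol of 8 is still acylated.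

8 to 6 and 7: C3–C3a and O1–C7a are cut. This removes the heterocycle, divides the molecule into two pieces of similar size, lets ring A be bought complete as 7, and moves both stereocentres into 6. The forward step must alkylate only the C–H at C3a of 7, open 6 at C3 with inversion and not at benzylic C2, and close the ring through the C2 alkoxide. The (2R,3S) cis isomer of 6 is the one that maps onto (2S,3R) in 8.

6 to 5: the two C–O bonds of the oxirane are cut. Both stereocentres are reduced to one Z double bond. The forward step must choose one enantioface of a Z aryl alkene and keep the cis geometry.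

5 to 4: the Z double bond is taken back to the triple bond. Geometry then comes from syn addition of hydrogen. The forward step must stop at the alkene without isomerisation and without hydrogenolysis of the benzylic ether.

4 to 2 and 3: the aryl–alkynyl bond is cut. The whole C2–C3–CH2O unit comes from 3 with its ether already in place, which saves a protection step. The forward step must couple an unactivated aryl bromide without touching the aryl ester.

2 to 1: the ester C–O bond is cut; 1 is purchased. Acylation comes first so that no free phenol meets palladium or oxidants.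

## Other disconnections considered

Alternative 1: The cut goes through C2–aryl (syringyl) and C3–C3a and leaves the heterocycle open.
- Forward key step: aryllithium A2 would add to E-alkenyl boronate A3 to give ate complex A4. An aryl palladium species from aryl bromide A5 (Pd(OAc)2, a chiral ferrocenyl diphosphine of the MandyPhos type, NaOTf to take up halide) would induce a 1,2-shift of the syringyl group from boron to C2 while palladium bonds to C3 on the opposite face. Reductive elimination would give boronate A1.
- In its favour: two C–C bonds and both stereocentres arise in one ligand-controlled catalytic step. The relative configuration follows from the E geometry and the anti addition, and there is no regiochemical ambiguity.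
- Better than the chosen plan on two points: absolute control inside the bond-forming step, and regiochemical certainty.
- Against it here: β-substituted alkenyl pinacol ate complexes are prone to transfer the alkenyl group directly (Suzuki–Miyaura pathway). The secondary alkyl palladium at C3 has a β-silyloxy group and β-hydrogens. No ring is formed, and ring A must be bought as a nitrile and fluoride.
- The sequence would continue with C–B oxidation that spares the nitrile, fluoride displacement to close O1–C7a, methyl addition to the nitrile, and two deprotections. One of these is a hydrogenolysis next to a benzylic C–O bond and an aryl ketone.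
- Comparison: structurally both plans join the same two arenes through C2–C3. Mechanistically the alternative rests on a demonstrated reaction class and is the equal or the better there. In step economy it is the poorer: about five steps after the key step and a custom bromide, against two steps and a catalogue iodide.

Alternative 2: The cut goes through C2–C3 and O1–C7a, a formal (3+2) union of a C3–ring A unit with the syringyl aldehyde.
- Forward key step: enolisation of imide A7 with Bu2BOTf and iPr2NEt and addition to aldehyde A8 through a closed chair transition state would set C2 and C3 syn under control of the (S)-4-benzyl oxazolidinone. After release of the boron aldolate, KHMDS would form the C2 alkoxide, which displaces the fluoride para to the nitrile and closes the ring to imide A6. The syn aldol corresponds to the trans ring and the (S) auxiliary to the (2S,3R) series of 10.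
- In its favour: the stereocontrol is the most predictable of all the plans, and on this point the alternative is better than the chosen plan. The closure is an activated five-membered ipso substitution.
- Against it here: an α-aryl aldolate under KHMDS is set up for retro-aldol cleavage. A6 has an acidic C3–H beside a good aryloxide leaving group at C2, so β-elimination and epimerisation threaten. The auxiliary is stoichiometric and A7 needs a non-commercial arylacetic acid.
- Afterwards the auxiliary must be removed reductively, a methyl group added to the nitrile, and the benzyl ether cleaved.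
- Comparison: structurally it forms C2–C3 instead of C3–C3a and again carries ring A in disguise, whereas the chosen plan uses ring A with its acetyl group in place. Mechanistically every step is of a known type (equal or better). In step economy it is longer by roughly three to four steps.

Alternative 3: The cut goes through C3a–C4 and C5–C6, so ring A is made last.
- Forward key step: diene A10 would add but-3-yn-2-one A11 in a Diels–Alder reaction. The ring oxygen on C7a and the terminal methoxy group make C3a the nucleophilic diene terminus. It pairs with the unsubstituted alkyne carbon and places the acetyl group at C5. Loss of the C6 methoxy group with the C3a hydrogen would aromatise the adduct to A9.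
- In its favour: acetyl and C7 methoxy arrive in a defined pattern. C2 and C3 are set beforehand on lactone A12 by established methods and are not touched by the key step, so in stereochemical security it is the equal or the better. A9 is two deprotections from 10.
- Against it here: A10 is a very electron-rich, hydrolysis-prone bis(enol ether). It needs two further operations from A12 (O-phosphorylation of the lactone enolate, then a cross-coupling that brings in the dimethoxyvinyl unit). Its C3–H is allylic to the diene, and the C7 methoxy group directs the opposite way and may erode regioselectivity. A12 itself costs four to five steps.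
- Comparison: structurally it builds a benzene ring that the chosen plan buys. Mechanistically the cycloaddition and aromatisation are of a known type but with an untested diene. Step economy is clearly worse (ten or more steps).

Key step: step 5

Assumption: 3 and 7 are treated as catalogue compounds, and the (R,R) catalyst of step 4 is taken to induce the same sense as with cis-β-methylstyrene (benzylic carbon R); the configuration of 6 has to be confirmed before step 5.

## Route

Step 1
Reactants: 1 4-bromo-2,6-dimethoxyphenol
Product: 2 4-bromo-2,6-dimethoxyphenyl pivalate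
Conditions: PivCl (1.3 equiv), Et3N (2 equiv), DMAP (10 mol %), CH2Cl2, 0 °C to rt
Reagents that add atoms: pivaloyl chloride, CC(C)(C)C(Cl)=O
Why: DMAP-catalysed O-acylation of a phenol; the pivalate withdraws electron density from the ring, resists amine and carbonate bases and leaves at the end by mild methanolysis.

Step 2
Reactants: 2 4-bromo-2,6-dimethoxyphenyl pivalate; 3 1-methoxy-4-[(prop-2-yn-1-yloxy)methyl]benzene (4-methoxybenzyl propargyl ether)
Product: 4 2,6-dimethoxy-4-{3-[(4-methoxybenzyl)oxy]prop-1-yn-1-yl}phenyl pivalate
Conditions: 3 (1.3 equiv), Pd(PPh3)2Cl2 (3 mol %), CuI (5 mol %), Et3N/THF 1:1, 65 °C, degassed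
Reagents that add atoms: none
Why: Sonogashira coupling of an aryl bromide with a terminal alkyne; the hindered aryl ester and the benzylic ether are inert to Pd(PPh3)2Cl2/CuI and triethylamine.

Step 3
Reactants: 4 2,6-dimethoxy-4-{3-[(4-methoxybenzyl)oxy]prop-1-yn-1-yl}phenyl pivalate
Product: 5 2,6-dimethoxy-4-{(Z)-3-[(4-methoxybenzyl)oxy]prop-1-en-1-yl}phenyl pivalate
Conditions: H2 (1 atm), Pd/CaCO3 poisoned with Pb(OAc)2, quinoline, EtOAc, rt, stopped after 1 equiv H2
Reagents that add atoms: none
Why: Lindlar semi-hydrogenation; syn delivery of hydrogen on the poisoned palladium surface sets the Z double bond, quinoline and control of hydrogen uptake suppress over-reduction, and the benzylic ether is not hydrogenolysed on this catalyst.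

Step 4
Reactants: 5 2,6-dimethoxy-4-{(Z)-3-[(4-methoxybenzyl)oxy]prop-1-en-1-yl}phenyl pivalate
Product: 6 2,6-dimethoxy-4-[(2R,3S)-3-{[(4-methoxybenzyl)oxy]methyl}oxiran-2-yl]phenyl pivalate (cis-epoxide)
Conditions: (R,R)-N,N'-bis(3,5-di-tert-butylsalicylidene)-1,2-cyclohexanediamine manganese chloride (trivalent manganese, 5 mol %), 4-phenylpyridine N-oxide (20 mol %), aq. NaOCl buffered to pH 11.3, CH2Cl2, 0 °C
Reagents that add atoms: sodium hypochlorite, [Na+].[O-]Cl
Why: Jacobsen–Katsuki epoxidation, the method of choice for cis-disubstituted aryl alkenes; the oxo-manganese salen complex delivers oxygen to one enantioface and sets both stereocentres, the cis relation coming from the Z alkene. The N-oxide and the low temperature limit stepwise leakage to the trans-epoxide, which is removed by chromatography; the buffered pH spares the pivalate.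

Step 5
Reactants: 6 2,6-dimethoxy-4-[(2R,3S)-3-{[(4-methoxybenzyl)oxy]methyl}oxiran-2-yl]phenyl pivalate; 7 1-(4-iodo-3-methoxyphenyl)ethanone
Product: 8 4-[(2S,3R)-5-acetyl-7-methoxy-3-{[(4-methoxybenzyl)oxy]methyl}-2,3-dihydro-1-benzofuran-2-yl]-2,6-dimethoxyphenyl pivalate (trans)
Conditions: 6 (1.3 equiv, excess recovered), Pd(OAc)2 (10 mol %), P(2-furyl)3 (25 mol %), norbornene (1.0 equiv), Cs2CO3 (2.5 equiv), DMF, 90 °C, argon
Reagents that add atoms: none
Why: Proposed new method: zerovalent palladium inserts into the C–I bond of 7, norbornene inserts and the only free ortho C–H (C3a) is palladated to an aryl–norbornyl palladacycle of divalent palladium; this nucleophilic palladacycle is expected to open 6 at C3 in an SN2 manner to a tetravalent palladium alkyl, reductive elimination forms C3–C3a, norbornene is extruded, and the tethered C2 alkoxide binds the aryl palladium centre and closes O1–C7a by C–O reductive elimination. The closest known reaction type is the palladium/norbornene annulation of ortho-substituted aryl iodides with terminal epoxides to 2-substituted 2,3-dihydrobenzofurans; a 2,3-disubstituted aryl epoxide lies outside that scope. The one ring formed is the five-membered dihydrofuran, closed by ipso C(aryl)–O reductive elimination from a six-membered aryl palladium alkoxide chelate. No stereocentre is created: C2 keeps its configuration because its C–O bond is never broken, and C3 is inverted by the backside opening, so the cis-epoxide becomes the trans (2S,3R) ring. The step needs site selectivity on the arene, secured by the C7 methoxy group that blocks the second ortho position, and it needs opening at C3 instead of benzylic C2, for which the substrate offers the pivaloyloxy-deactivated aryl ring (no benzylic cation character) and the greater bulk at C2 towards a very large nucleophile. The non-transferable 4-methoxybenzyl ether leaves only the C2 alkoxide available for closure, and the acetyl group should remain a spectator under carbonate base with a triarylphosphine.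

Step 6
Reactants: 8 4-[(2S,3R)-5-acetyl-7-methoxy-3-{[(4-methoxybenzyl)oxy]methyl}-2,3-dihydro-1-benzofuran-2-yl]-2,6-dimethoxyphenyl pivalate
Product: 9 4-[(2S,3R)-5-acetyl-3-(hydroxymethyl)-7-methoxy-2,3-dihydro-1-benzofuran-2-yl]-2,6-dimethoxyphenyl pivalate
Conditions: DDQ (1.3 equiv), CH2Cl2/pH 7 phosphate buffer 10:1, 0 °C to rt
Reagents that add atoms: none
Why: Oxidative cleavage of a 4-methoxybenzyl ether by DDQ (electron transfer, oxocarbenium ion, hydrolysis); the acyloxy-substituted C2 aryl ring and the acetyl-substituted ring A are too electron-poor to compete, and the phenol is still masked so that no quinone methide can form.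

Step 7
Reactants: 9 4-[(2S,3R)-5-acetyl-3-(hydroxymethyl)-7-methoxy-2,3-dihydro-1-benzofuran-2-yl]-2,6-dimethoxyphenyl pivalate
Product: 10 1-[(2S,3R)-2-(4-hydroxy-3,5-dimethoxyphenyl)-3-(hydroxymethyl)-7-methoxy-2,3-dihydro-1-benzofuran-5-yl]ethanone
Conditions: K2CO3 (1.5 equiv), MeOH, 20 °C; aq. NH4Cl
Reagents that add atoms: none
Why: Base-mediated methanolysis of an aryl ester; aryl pivalates are far more labile than alkyl esters, so carbonate in methanol at ambient temperature should suffice and the short, mild exposure keeps the phenoxide from opening C2–O1. C2 and C3 are not touched.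

## Compound list

1 | 4-bromo-2,6-dimethoxyphenol | COc1cc(Br)cc(OC)c1O | starting material
2 | 4-bromo-2,6-dimethoxyphenyl pivalate | COc1cc(Br)cc(OC)c1OC(=O)C(C)(C)C | intermediate
3 | 1-methoxy-4-[(prop-2-yn-1-yloxy)methyl]benzene | C#CCOCc1ccc(OC)cc1 | starting material
4 | 2,6-dimethoxy-4-{3-[(4-methoxybenzyl)oxy]prop-1-yn-1-yl}phenyl pivalate | COc1cc(C#CCOCc2ccc(OC)cc2)cc(OC)c1OC(=O)C(C)(C)C | intermediate
5 | 2,6-dimethoxy-4-{(Z)-3-[(4-methoxybenzyl)oxy]prop-1-en-1-yl}phenyl pivalate | COc1cc(/C=C\COCc2ccc(OC)cc2)cc(OC)c1OC(=O)C(C)(C)C | intermediate
6 | 2,6-dimethoxy-4-[(2R,3S)-3-{[(4-methoxybenzyl)oxy]methyl}oxiran-2-yl]phenyl pivalate | COc1cc([C@H]2O[C@H]2COCc2ccc(OC)cc2)cc(OC)c1OC(=O)C(C)(C)C | intermediate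
7 | 1-(4-iodo-3-methoxyphenyl)ethanone | CC(=O)c1ccc(I)c(OC)c1 | starting material
8 | 4-[(2S,3R)-5-acetyl-7-methoxy-3-{[(4-methoxybenzyl)oxy]methyl}-2,3-dihydro-1-benzofuran-2-yl]-2,6-dimethoxyphenyl pivalate | COc1cc([C@H]2Oc3c(OC)cc(C(C)=O)cc3[C@@H]2COCc2ccc(OC)cc2)cc(OC)c1OC(=O)C(C)(C)C | intermediate
9 | 4-[(2S,3R)-5-acetyl-3-(hydroxymethyl)-7-methoxy-2,3-dihydro-1-benzofuran-2-yl]-2,6-dimethoxyphenyl pivalate | COc1cc([C@H]2Oc3c(OC)cc(C(C)=O)cc3[C@@H]2CO)cc(OC)c1OC(=O)C(C)(C)C | intermediate
10 | 1-[(2S,3R)-2-(4-hydroxy-3,5-dimethoxyphenyl)-3-(hydroxymethyl)-7-methoxy-2,3-dihydro-1-benzofuran-5-yl]ethanone | COc1cc([C@H]2Oc3c(OC)cc(C(C)=O)cc3[C@@H]2CO)cc(OC)c1O | target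

## Step count and least certain steps

Total steps: 7. Longest linear sequence: 7 steps (1 to 10); 3 and 7 are purchased.

Step 5 (the new method). Three processes are most likely to go wrong:
- Regiochemical leakage: the oxirane opens at benzylic C2, the site most nucleophiles prefer, which would lead to the 3-aryl-2-(alkoxymethyl) isomer.
- No opening at all: the crowded palladacycle may fail to open a doubly secondary oxirane, so that the aryl palladium species is diverted into reduction, homo-coupling or norbornene-containing products.
- Iodide-mediated opening and reclosure of the oxirane, which would erode the cis geometry or route the alkylation through an iodohydrin with net retention at C3.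

The fallback uses known reaction types only; it sets out from 2 and returns at 9.
- Stille coupling of 2 with (E)-3-(tributylstannyl)prop-2-en-1-ol (Pd(PPh3)4, toluene, 100 °C) would give the E-allylic alcohol F1.
- Methyl chloroformate and pyridine convert it into the allylic methyl carbonate F2.
- Iodination of 1-(4-hydroxy-3-methoxyphenyl)ethanone with N-iodosuccinimide gives the iodophenol F3.
- Its sodium phenoxide (NaH, 1 equiv) is allylated with F2 under [Ir(cod)Cl]2 and a binaphthol-derived bis(1-phenylethyl)phosphoramidite. This branched-selective, enantioselective allylic etherification sets C2 in the (S)-aryl allyl ether F4; the ligand enantiomer has to be chosen for this sense.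
- Oxygenative 5-exo radical cyclisation (Bu3SnH added slowly, dry air, toluene, 0 °C to rt) forms C3–C3a from the aryl radical at C3a. The C2 aryl group directs the new CH2 group trans, and O2 traps the primary radical as hydroperoxide F5, which PPh3 reduces to 9.
- The route then continues with step 7; the 4-methoxybenzyl ether and step 6 are not needed.

Step 4. The likely failures are stepwise collapse of the manganese–oxygen adduct with bond rotation (partial loss of cis geometry), incomplete enantioface selection for an alkene with an allylic oxygen, and electrophilic chlorination of the methoxylated rings by hypochlorite.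

The fallback sets out from 2 and returns at 6.
- Sonogashira coupling of 2 with propargyl alcohol gives the propargylic alcohol F6, and semi-hydrogenation as in step 3 gives the Z-allylic alcohol F7.
- Sharpless asymmetric epoxidation (Ti(OiPr)4, L-(+)-diisopropyl tartrate, tert-butyl hydroperoxide, 4 Å sieves, CH2Cl2, −20 °C) is concerted and hydroxyl-directed, so the geometry cannot leak. It should give the cis-epoxy alcohol F8 with the configuration of 6; the tartrate is chosen by the standard facial model and must be confirmed.
- O-Alkylation with 4-methoxybenzyl bromide (NaH, Bu4NI, THF, 0 °C) returns to 6.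

Step 6. The likely failure is over-oxidation: hydride abstraction at C2 with dehydrogenation to the benzofuran, or attack on the oxygenated arenes, before the ether is fully cleaved.

The fallback replaces the oxidatively cleaved ether by an acid-labile one; it sets out from 2 and returns at 9.
- Sonogashira coupling of 2 with 3-(methoxymethoxy)prop-1-yne (C#CCOCOC) gives the alkyne F9.
- Steps 3 to 5 carried out in this series give the Z-alkene F10, the cis-epoxide F11 and the dihydrobenzofuran F12.
- Methanolic HCl at 40 °C removes the methoxymethyl group by acetal exchange and gives 9. The electron-poor C2 aryl ring should protect C2–O1 against ionisation.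

Step 3. The likely failures are over-reduction to the saturated ether and Z-to-E isomerisation on the palladium surface; both lower the geometric purity that steps 4 and 5 transmit to the ring.

The fallback builds the Z double bond by cross-coupling instead of reduction; it sets out from 3 (with 2 as partner) and returns at 5.
- Rhodium-catalysed trans-hydroboration of 3 with pinacolborane ([Rh(cod)Cl]2, P(iPr)3, Et3N, cyclohexane, rt) gives the Z-alkenyl boronate F13.
- Suzuki–Miyaura coupling with 2 (Pd(dppf)Cl2, K3PO4, THF/H2O, 50 °C) proceeds with retention of geometry and gives 5, replacing steps 2 and 3.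

## Further compounds

F1 | step 5 | 4-[(E)-3-hydroxyprop-1-en-1-yl]-2,6-dimethoxyphenyl pivalate | COc1cc(/C=C/CO)cc(OC)c1OC(=O)C(C)(C)C
F2 | step 5 | (E)-3-[3,5-dimethoxy-4-(pivaloyloxy)phenyl]allyl methyl carbonate | COC(=O)OC/C=C/c1cc(OC)c(OC(=O)C(C)(C)C)c(OC)c1
F3 | step 5 | 1-(4-hydroxy-3-iodo-5-methoxyphenyl)ethanone | CC(=O)c1cc(I)c(O)c(OC)c1
F4 | step 5 | 4-[(S)-1-(4-acetyl-2-iodo-6-methoxyphenoxy)prop-2-en-1-yl]-2,6-dimethoxyphenyl pivalate | COc1cc([C@H](C=C)Oc2c(I)cc(C(C)=O)cc2OC)cc(OC)c1OC(=O)C(C)(C)C
F5 | step 5 | 4-[(2S,3R)-5-acetyl-3-(hydroperoxymethyl)-7-methoxy-2,3-dihydro-1-benzofuran-2-yl]-2,6-dimethoxyphenyl pivalate | COc1cc([C@H]2Oc3c(OC)cc(C(C)=O)cc3[C@@H]2COO)cc(OC)c1OC(=O)C(C)(C)C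
F6 | step 4 | 4-(3-hydroxyprop-1-yn-1-yl)-2,6-dimethoxyphenyl pivalate | COc1cc(C#CCO)cc(OC)c1OC(=O)C(C)(C)C
F7 | step 4 | 4-[(Z)-3-hydroxyprop-1-en-1-yl]-2,6-dimethoxyphenyl pivalate | COc1cc(/C=C\CO)cc(OC)c1OC(=O)C(C)(C)C
F8 | step 4 | 4-[(2R,3S)-3-(hydroxymethyl)oxiran-2-yl]-2,6-dimethoxyphenyl pivalate | COc1cc([C@H]2O[C@H]2CO)cc(OC)c1OC(=O)C(C)(C)C
F9 | step 6 | 2,6-dimethoxy-4-[3-(methoxymethoxy)prop-1-yn-1-yl]phenyl pivalate | COCOCC#Cc1cc(OC)c(OC(=O)C(C)(C)C)c(OC)c1
F10 | step 6 | 2,6-dimethoxy-4-[(Z)-3-(methoxymethoxy)prop-1-en-1-yl]phenyl pivalate | COCOC/C=C\c1cc(OC)c(OC(=O)C(C)(C)C)c(OC)c1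
F11 | step 6 | 2,6-dimethoxy-4-[(2R,3S)-3-[(methoxymethoxy)methyl]oxiran-2-yl]phenyl pivalate | COc1cc([C@H]2O[C@H]2COCOC)cc(OC)c1OC(=O)C(C)(C)C
F12 | step 6 | 4-[(2S,3R)-5-acetyl-7-methoxy-3-[(methoxymethoxy)methyl]-2,3-dihydro-1-benzofuran-2-yl]-2,6-dimethoxyphenyl pivalate | COc1cc([C@H]2Oc3c(OC)cc(C(C)=O)cc3[C@@H]2COCOC)cc(OC)c1OC(=O)C(C)(C)C
F13 | step 3 | (Z)-2-{3-[(4-methoxybenzyl)oxy]prop-1-en-1-yl}-4,4,5,5-tetramethyl-1,3,2-dioxaborolane | COc1ccc(COC/C=C\B2OC(C)(C)C(C)(C)O2)cc1
A1 | alternative 1 | 3-[(2R,3S)-3-[4-(benzyloxy)-3,5-dimethoxyphenyl]-1-[(tert-butyldimethylsilyl)oxy]-3-(4,4,5,5-tetramethyl-1,3,2-dioxaborolan-2-yl)propan-2-yl]-4-fluoro-5-methoxybenzonitrile | COc1cc([C@@H](B2OC(C)(C)C(C)(C)O2)[C@@H](CO[Si](C)(C)C(C)(C)C)c2cc(C#N)cc(OC)c2F)cc(OC)c1OCc1ccccc1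
A2 | alternative 1 | [4-(benzyloxy)-3,5-dimethoxyphenyl]lithium | [Li]c1cc(OC)c(OCc2ccccc2)c(OC)c1
A3 | alternative 1 | (E)-tert-butyldimethyl{[3-(4,4,5,5-tetramethyl-1,3,2-dioxaborolan-2-yl)prop-2-en-1-yl]oxy}silane | CC(C)(C)[Si](C)(C)OC/C=C/B1OC(C)(C)C(C)(C)O1
A4 | alternative 1 | lithium [4-(benzyloxy)-3,5-dimethoxyphenyl][(E)-3-[(tert-butyldimethylsilyl)oxy]prop-1-en-1-yl](pinacolato)borate | [Li+].COc1cc([B-]2(/C=C/CO[Si](C)(C)C(C)(C)C)OC(C)(C)C(C)(C)O2)cc(OC)c1OCc1ccccc1
A5 | alternative 1 | 3-bromo-4-fluoro-5-methoxybenzonitrile | N#Cc1cc(Br)c(F)c(OC)c1
A6 | alternative 2 | (4S)-4-benzyl-3-{[(2S,3S)-2-[4-(benzyloxy)-3,5-dimethoxyphenyl]-5-cyano-7-methoxy-2,3-dihydro-1-benzofuran-3-yl]carbonyl}-1,3-oxazolidin-2-one | COc1cc([C@H]2Oc3c(OC)cc(C#N)cc3[C@@H]2C(=O)N2[C@@H](Cc3ccccc3)COC2=O)cc(OC)c1OCc1ccccc1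
A7 | alternative 2 | (4S)-4-benzyl-3-[2-(5-cyano-2-fluoro-3-methoxyphenyl)acetyl]-1,3-oxazolidin-2-one | COc1cc(C#N)cc(CC(=O)N2[C@@H](Cc3ccccc3)COC2=O)c1F
A8 | alternative 2 | 4-(benzyloxy)-3,5-dimethoxybenzaldehyde | COc1cc(C=O)cc(OC)c1OCc1ccccc1
A9 | alternative 3 | 1-[(2S,3R)-2-[4-(benzyloxy)-3,5-dimethoxyphenyl]-3-{[(tert-butyldimethylsilyl)oxy]methyl}-7-methoxy-2,3-dihydro-1-benzofuran-5-yl]ethanone | COc1cc([C@H]2Oc3c(OC)cc(C(C)=O)cc3[C@@H]2CO[Si](C)(C)C(C)(C)C)cc(OC)c1OCc1ccccc1
A10 | alternative 3 | {[(2S,3R)-2-[4-(benzyloxy)-3,5-dimethoxyphenyl]-5-[(Z)-1,2-dimethoxyvinyl]-2,3-dihydrofuran-3-yl]methoxy}(tert-butyl)dimethylsilane | COc1cc([C@H]2OC(/C(OC)=C/OC)=C[C@@H]2CO[Si](C)(C)C(C)(C)C)cc(OC)c1OCc1ccccc1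
A11 | alternative 3 | but-3-yn-2-one | CC(=O)C#C
A12 | alternative 3 | (4R,5S)-5-[4-(benzyloxy)-3,5-dimethoxyphenyl]-4-{[(tert-butyldimethylsilyl)oxy]methyl}dihydrofuran-2(3H)-one | COc1cc([C@H]2OC(=O)C[C@@H]2CO[Si](C)(C)C(C)(C)C)cc(OC)c1OCc1ccccc1
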